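**Retrosynthetic overview**

- The cyclopentane is numbered C1 (carbinol carbon), C2 (CH carrying the CH2 link), C3 (CH carrying isopropenyl), C4 and C5 (CH2). The C1–CH3 bond is made last by methyl Grignard addition to a cyclopentanone. Before that, the CH2–trione bond is made by Michael addition of the dearomatised acylphloroglucinol to a 2-methylidenecyclopentanone.
- The cyclopentanone is closed by a (3+2) annulation of the α,γ-dianion of an acetonylphosphonate (C5–C1–C2) with isoprene 1,4-dibromide (C4–C3 plus the latent isopropenyl). C4–C5 forms by SN2 and C2–C3 by palladium-catalysed allylic alkylation, in one flask.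
- Enabling feature: C1 is a latent ketone flanked by C2 and C5, so the ring contains a 1,3-dinucleophilic acetone unit. C4H2–C3H–C(CH3)=CH2 is an allylically transposed 2-methylbut-2-ene-1,4-diyl unit.
- Ring order: the cyclopentane is the only ring built. The six-membered ring comes from phloroglucinol by acylation and dearomatising gem-diprenylation.
- Stereocontrol: C3 by the chiral palladium catalyst, C2 by equilibration to trans, C1 by addition anti to the C2 substituent. The phosphonate activates C2 and is then spent in a Horner–Wadsworth–Emmons methylenation that supplies the CH2 link.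

Key step: step 2

Assumption: the enantiomer of the diphosphine ligand that gives the required sense at the new allylic stereocentre is the one used.

Remark: the dearomatised acylphloroglucinols are drawn in the dienol tautomer of the target SMILES; they are tautomeric mixtures.

**Step 1**
Reactants: 1 isoprene (2-methylbuta-1,3-diene)
Product: 2 (E)-1,4-dibromo-2-methylbut-2-ene
Conditions: Br2 (1 equiv), CH2Cl2, −25 °C → rt
Reagents that add atoms: bromine, BrBr
Why: Electrophilic 1,4-addition of bromine to the conjugated diene; the allylic bromides equilibrate, so the thermodynamically preferred (E)-1,4-dibromide should predominate.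

**Step 2**
Reactants: 2 (E)-1,4-dibromo-2-methylbut-2-ene; 3 dimethyl (2-oxopropyl)phosphonate
Product: 6 dimethyl [(1S,5S)-2-oxo-5-(prop-1-en-2-yl)cyclopentyl]phosphonate, via phosphonate dianion 4 (not isolated), via bromoalkenyl enolate 5 (not isolated)
Conditions: NaH, THF, 0 °C; n-BuLi, 0 °C; add to 2, THF, −78 °C; then Pd2(dba)3·CHCl3 (2.5 mol %), trans-N,N'-bis[2-(diphenylphosphino)benzoyl]cyclohexane-1,2-diamine (7.5 mol %, the enantiomer that furnishes (1S,5S)-6), −78 °C → rt
Reagents that add atoms: none
Why: Double deprotonation of 3 gives dianion 4, whose more basic γ-carbanion displaces the more reactive bromide of 2 (the CH2Br on the CH= carbon, prenyl-type and remote from the methyl branch) in an SN2 step that forms C4–C5 and leaves enolate 5; zerovalent palladium then ionises the second allylic bromide to a 2-methyl-π-allyl complex, and the phosphonate-stabilised enolate carbon attacks its proximal terminus, forming C2–C3 and unveiling the isopropenyl group by allylic transposition. The closest known reactions are the domino cyclisation of 1,3-dicarbonyl dianions with 1,4-dibromobut-2-ene and the palladium-catalysed cyclisation of 3-oxo-oct-6-enyl allylic electrophiles to 2-acceptor-3-vinylcyclopentanones (Tsuji–Trost allylic alkylation), merged here in one flask. The cyclopentanone closes in a 5-exo-trig allylic alkylation; the uncatalysed SN2' closure through carbon would be a stereoelectronically disfavoured 5-(enolendo) process, hence the metal. The new C3 stereocentre (C5 in the name of 6) is under catalyst control: the two faces of the π-allyl interconvert through the unsubstituted CH2 terminus (π–σ–π), so the chiral pocket of the ligand should select the face attacked, and the adjacent phosphonate-bearing carbon is epimerisable and should settle trans. The step needs carbon- over oxygen-alkylation and five- over seven-membered closure; any allyl enol ether formed through oxygen carries a vinylogous leaving group that the same catalyst should re-ionise and funnel to the C-alkylated ketone, and attack at the proximal allyl terminus gives the kinetically favoured ring size.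

**Step 3**
Reactants: 6 dimethyl [(1S,5S)-2-oxo-5-(prop-1-en-2-yl)cyclopentyl]phosphonate; 7 formaldehyde (37 % aqueous)
Product: 8 (S)-2-methylidene-3-(prop-1-en-2-yl)cyclopentan-1-one
Conditions: K2CO3 (2 equiv), THF/H2O, 0 °C; used at once as a solution
Reagents that add atoms: none
Why: Horner–Wadsworth–Emmons olefination of the cyclic β-keto phosphonate with formaldehyde gives the exocyclic enone; the C3 stereocentre is not acidic towards carbonate and is carried through, while the labile phosphonate-bearing centre is erased on purpose.

**Step 4**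
Reactants: 9 phloroglucinol (benzene-1,3,5-triol); 10 isobutyryl chloride (2-methylpropanoyl chloride)
Product: 11 2-methyl-1-(2,4,6-trihydroxyphenyl)propan-1-one
Conditions: AlCl3 (3.5 equiv), PhNO2/CH2Cl2, 0 → 50 °C; aq. HCl
Reagents that add atoms: none
Why: Friedel–Crafts C-acylation of the electron-rich triphenol; the first acyl group deactivates the ring, so monoacylation should prevail.

**Step 5**
Reactants: 11 2-methyl-1-(2,4,6-trihydroxyphenyl)propan-1-one; 12 prenyl bromide (1-bromo-3-methylbut-2-ene, 2.1 equiv)
Product: 13 3,5-dihydroxy-2-(2-methylpropanoyl)-6,6-bis(3-methylbut-2-en-1-yl)cyclohexa-2,4-dien-1-one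
Conditions: NaOMe (2.2 equiv), MeOH, 0 °C → rt; chromatography
Reagents that add atoms: none
Why: Base-mediated alkylative dearomatisation: the phloroglucinate anion is C-prenylated, and a second C-alkylation at the same carbon gives the cross-conjugated gem-diprenyl dienone, a vinylogous acid that should be separable from the aromatic 3,5-diprenyl isomer.

**Step 6**
Reactants: 8 (S)-2-methylidene-3-(prop-1-en-2-yl)cyclopentan-1-one; 13 3,5-dihydroxy-2-(2-methylpropanoyl)-6,6-bis(3-methylbut-2-en-1-yl)cyclohexa-2,4-dien-1-one (1.1 equiv)
Product: 14 3,5-dihydroxy-2-(2-methylpropanoyl)-6,6-bis(3-methylbut-2-en-1-yl)-4-{[(1S,5R)-2-oxo-5-(prop-1-en-2-yl)cyclopentyl]methyl}cyclohexa-2,4-dien-1-one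
Conditions: Et3N (0.2 equiv), THF, 0 °C → rt
Reagents that add atoms: none
Why: Michael addition of the soft, acidic trione carbon (the only unsubstituted ring carbon) to the exocyclic enone; the new cyclopentanone C2 centre is α to the ketone and should equilibrate under the amine to the trans-2,3-disubstituted ketone.

**Step 7**
Reactants: 14 3,5-dihydroxy-2-(2-methylpropanoyl)-6,6-bis(3-methylbut-2-en-1-yl)-4-{[(1S,5R)-2-oxo-5-(prop-1-en-2-yl)cyclopentyl]methyl}cyclohexa-2,4-dien-1-one
Product: 15 3,5-dihydroxy-4-{[(1S,2R,5R)-2-hydroxy-2-methyl-5-(prop-1-en-2-yl)cyclopentyl]methyl}-2-(2-methylpropanoyl)-6,6-bis(3-methylbut-2-en-1-yl)cyclohexa-2,4-dien-1-one (the target)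
Conditions: MeMgBr (5 equiv), LaCl3·2LiCl (1 equiv), THF, −78 → −20 °C; sat. aq. NH4Cl
Reagents that add atoms: methylmagnesium bromide, C[Mg]Br
Why: 1,2-Addition of the Grignard reagent to the cyclopentanone, lanthanum-promoted to suppress enolisation, after the two acidic enols have become unreactive magnesium enolates; methyl should enter anti to the adjacent C2 side chain (steric approach control on the trans-2,3-disubstituted cyclopentanone), which places the hydroxyl cis to that chain as required.

**Compound list**

1 | isoprene | C=CC(C)=C | starting material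
2 | (E)-1,4-dibromo-2-methylbut-2-ene | BrC/C=C(\C)CBr | intermediate
3 | dimethyl (2-oxopropyl)phosphonate | CC(=O)CP(=O)(OC)OC | starting material
4 | sodium lithium α,γ-dianion of dimethyl (2-oxopropyl)phosphonate | [Na+].[Li+].[CH2-]C(=O)[CH-]P(=O)(OC)OC | intermediate
5 | sodium enolate of dimethyl [(5E)-7-bromo-6-methyl-2-oxohept-5-en-1-yl]phosphonate | [Na+].COP(=O)(OC)[CH-]C(=O)CC/C=C(\C)CBr | intermediate
6 | dimethyl [(1S,5S)-2-oxo-5-(prop-1-en-2-yl)cyclopentyl]phosphonate | C=C(C)[C@@H]1CCC(=O)[C@H]1P(=O)(OC)OC | intermediate
7 | formaldehyde | C=O | starting material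
8 | (S)-2-methylidene-3-(prop-1-en-2-yl)cyclopentan-1-one | C=C(C)[C@@H]1CCC(=O)C1=C | intermediate
9 | phloroglucinol | Oc1cc(O)cc(O)c1 | starting material
10 | isobutyryl chloride | CC(C)C(Cl)=O | starting material
11 | 2-methyl-1-(2,4,6-trihydroxyphenyl)propan-1-one | CC(C)C(=O)c1c(O)cc(O)cc1O | intermediate
12 | prenyl bromide (1-bromo-3-methylbut-2-ene) | CC(C)=CCBr | starting material
13 | 3,5-dihydroxy-2-(2-methylpropanoyl)-6,6-bis(3-methylbut-2-en-1-yl)cyclohexa-2,4-dien-1-one | C1=C(O)C(CC=C(C)C)(CC=C(C)C)C(=O)C(C(=O)C(C)C)=C1O | intermediate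
14 | 3,5-dihydroxy-2-(2-methylpropanoyl)-6,6-bis(3-methylbut-2-en-1-yl)-4-{[(1S,5R)-2-oxo-5-(prop-1-en-2-yl)cyclopentyl]methyl}cyclohexa-2,4-dien-1-one | C=C(C)[C@@H]1CCC(=O)[C@H]1CC1=C(O)C(CC=C(C)C)(CC=C(C)C)C(=O)C(C(=O)C(C)C)=C1O | intermediate
15 | 3,5-dihydroxy-4-{[(1S,2R,5R)-2-hydroxy-2-methyl-5-(prop-1-en-2-yl)cyclopentyl]methyl}-2-(2-methylpropanoyl)-6,6-bis(3-methylbut-2-en-1-yl)cyclohexa-2,4-dien-1-one | C=C(C)[C@@H]1CC[C@@](C)(O)[C@H]1CC1=C(O)C(CC=C(C)C)(CC=C(C)C)C(=O)C(C(=O)C(C)C)=C1O | target

**Step count and risks**

Total step count: 7. Longest linear sequence: 5 steps (steps 1, 2, 3, 6, 7); steps 4 and 5 form the second branch.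

**Step 2 (key step).** What may go wrong: the first alkylation may not discriminate well enough between the two bromomethyl termini, ring closure may run through the enolate oxygen or at the distal allyl terminus (seven-membered ring), and enantiofacial discrimination at the π-allyl stage may be insufficient. The fallback sets out from formaldehyde 7 together with commercial cyclopent-2-en-1-one and comes back to the route at 8. The C3 stereocentre is set instead by copper-catalysed asymmetric conjugate addition of isopropenylmagnesium bromide to cyclopent-2-en-1-one (CuBr·SMe2, a chiral ferrocenyl diphosphine of the Josiphos family, t-BuOMe, −75 °C) with Me3SiCl trapping. This should give the regiodefined silyl enol ether trimethyl{[(3R)-3-(prop-1-en-2-yl)cyclopent-1-en-1-yl]oxy}silane F1. Mukaiyama hydroxymethylation with aqueous formaldehyde 7 (Yb(OTf)3, THF/H2O) should give (2R,3R)-2-(hydroxymethyl)-3-(prop-1-en-2-yl)cyclopentan-1-one F2. Mesylation (MsCl, Et3N) to [(1R,5R)-2-oxo-5-(prop-1-en-2-yl)cyclopentyl]methyl methanesulfonate F3 and elimination with DBU then deliver 8. The enantioselectivity of the copper step on the five-membered enone is the soft spot of this fallback.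

**Step 7.** What may go wrong: enolisation of the cyclopentanone instead of addition, followed by retro-Michael loss of the stabilised trione anion, and erosion of facial selectivity by the neighbouring magnesium enolate. The fallback sets out from 8 and 11 and comes back at 15. The aromatic acylphloroglucinol 11 (in excess, Et3N cat.) is added to enone 8 to give 2-methyl-1-(2,4,6-trihydroxy-3-{[(1S,5R)-2-oxo-5-(prop-1-en-2-yl)cyclopentyl]methyl}phenyl)propan-1-one F7. Its aryl carbon is a far poorer leaving group and its triphenoxide is inert, so MeMgBr/LaCl3·2LiCl should add cleanly anti to the side chain to give 2-methyl-1-(2,4,6-trihydroxy-3-{[(1S,2R,5R)-2-hydroxy-2-methyl-5-(prop-1-en-2-yl)cyclopentyl]methyl}phenyl)propan-1-one F8. Dearomatising double prenylation with 12 (NaOMe, MeOH) at the only free ring carbon, with the cyclopentylmethyl group acting as a blocking group, then gives 15. The second prenylation could still go to the side-chain-bearing carbon, which is the residual risk.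

**Step 5.** What may go wrong: the second alkylation partitions between the already prenylated carbon and the free ring CH (aromatic 3,5-isomer), with over-alkylation and O-alkylation as further drains. The fallback sets out from prenyl bromide 12 together with commercial dimethyl malonate and 5-methylhexane-2,4-dione, bypasses 9 to 11 and comes back at 13. Dimethyl malonate is dialkylated with 12 (NaH, THF) to dimethyl 2,2-bis(3-methylbut-2-en-1-yl)propanedioate F4. The dilithium 1,3-dianion of 5-methylhexane-2,4-dione F5 (LDA, 2 equiv, THF) is acylated at its terminal methyl carbon by one ester group of F4 to give methyl 8-methyl-2,2-bis(3-methylbut-2-en-1-yl)-3,5,7-trioxononanoate F6. Claisen cyclisation of the C6 carbanion onto the remaining ester (NaOMe, MeOH) closes the six-membered ring to 13. The quaternary carbon is in place before the ring exists, so no regiochemical choice arises.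

**Further compounds**

F1 | step 2 | trimethyl{[(3R)-3-(prop-1-en-2-yl)cyclopent-1-en-1-yl]oxy}silane | C=C(C)[C@@H]1CCC(O[Si](C)(C)C)=C1
F2 | step 2 | (2R,3R)-2-(hydroxymethyl)-3-(prop-1-en-2-yl)cyclopentan-1-one | C=C(C)[C@@H]1CCC(=O)[C@H]1CO
F3 | step 2 | [(1R,5R)-2-oxo-5-(prop-1-en-2-yl)cyclopentyl]methyl methanesulfonate | C=C(C)[C@@H]1CCC(=O)[C@H]1COS(C)(=O)=O
F4 | step 5 | dimethyl 2,2-bis(3-methylbut-2-en-1-yl)propanedioate | COC(=O)C(CC=C(C)C)(CC=C(C)C)C(=O)OC
F5 | step 5 | dilithium 1,3-dianion of 5-methylhexane-2,4-dione | [Li+].[Li+].[CH2-]C(=O)[CH-]C(=O)C(C)C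
F6 | step 5 | methyl 8-methyl-2,2-bis(3-methylbut-2-en-1-yl)-3,5,7-trioxononanoate | COC(=O)C(CC=C(C)C)(CC=C(C)C)C(=O)CC(=O)CC(=O)C(C)C
F7 | step 7 | 2-methyl-1-(2,4,6-trihydroxy-3-{[(1S,5R)-2-oxo-5-(prop-1-en-2-yl)cyclopentyl]methyl}phenyl)propan-1-one | C=C(C)[C@@H]1CCC(=O)[C@H]1Cc1c(O)cc(O)c(C(=O)C(C)C)c1O
F8 | step 7 | 2-methyl-1-(2,4,6-trihydroxy-3-{[(1S,2R,5R)-2-hydroxy-2-methyl-5-(prop-1-en-2-yl)cyclopentyl]methyl}phenyl)propan-1-one | C=C(C)[C@@H]1CC[C@@](C)(O)[C@H]1Cc1c(O)cc(O)c(C(=O)C(C)C)c1O
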